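**Retrosynthetic overview**
1. Target ⇒ late acylation of the C15 alcohol of a 6‑O‑silyl germacradienolide with (2Z)‑2‑(acetoxymethyl)but‑2‑enoic acid, then desilylation.
2. Ten‑membered carbocycle, C6 and C7 ⇒ intramolecular CrCl2‑mediated allylation of an enal by a 3‑(bromomethyl)butenolide (C6–C7 bond).
3. Butenolide ⇒ ring‑closing metathesis of a 2‑(bromomethyl)acrylate of the C8 allylic alcohol; chain ⇒ Negishi alkyl–alkenyl coupling (C3–C4) and Zr‑catalysed carboalumination (E‑C1=C10).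
4. C8 ⇒ ketoreductase reduction of ethyl 4‑chloro‑3‑oxobutanoate; it is the only stereocentre carried into the cyclisation.
5. Ring order: five‑membered lactone (as butenolide) first, ten‑membered ring second.

Assumption: germacrane numbering is used for atom labels (C6 carbinol, C7/C8 ring fusion, C12 lactone carbonyl, C13 exocyclic methylene, C15 oxygenated methyl); the SMILES is read as (6R,7S,8S), 1(10)E, C3 cis to C6 across C4=C5, trans‑fused lactone, and a (2Z)‑acyl group on O15.

**Route**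

Step 1
Reactants: 1 ethyl 4-chloro-3-oxobutanoate
Product: 2 ethyl (3S)-4-chloro-3-hydroxybutanoate
Conditions: (S)-selective ketoreductase (NADPH-dependent carbonyl reductase, oxidoreductase class), NADP+ (cat.), i-PrOH as hydride donor, phosphate buffer pH 6.5 / n-butyl acetate, 30 °C
Reagents that add atoms: none
Why: Enzymatic asymmetric ketone reduction (ketoreductase) delivers hydride to one face of the prochiral β-keto ester and sets C8 as S in >99% ee, the only stereocentre not made by relay.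

Step 2
Reactants: 2 ethyl (3S)-4-chloro-3-hydroxybutanoate
Product: 3 ethyl (3S)-3-[(tert-butyldimethylsilyl)oxy]-4-chlorobutanoate
Conditions: TBSCl, imidazole, DMF, rt
Reagents that add atoms: tert-butyldimethylsilyl chloride, CC(C)(C)[Si](C)(C)Cl
Why: Silyl ether formation blocks retro-aldol, elimination and premature epoxide closure of the chlorohydrin in the following basic and Lewis-acidic steps.

Step 3
Reactants: 3 ethyl (3S)-3-[(tert-butyldimethylsilyl)oxy]-4-chlorobutanoate
Product: 4 (3S)-3-[(tert-butyldimethylsilyl)oxy]-4-chlorobutanal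
Conditions: i-Bu2AlH (1.1 equiv), CH2Cl2, −78 °C; aq. KNaC4H4O6 work-up
Reagents that add atoms: none
Why: Low-temperature DIBAL-H half-reduction of a β-silyloxy ester stops at the aldehyde through a stable tetrahedral aluminium acetal.

Step 4
Reactants: 4 (3S)-3-[(tert-butyldimethylsilyl)oxy]-4-chlorobutanal
Product: 5 tert-butyl{[(2S)-1-chloropent-4-yn-2-yl]oxy}dimethylsilane
Conditions: dimethyl (1-diazo-2-oxopropyl)phosphonate, K2CO3, MeOH, 0 °C to rt
Reagents that add atoms: dimethyl (1-diazo-2-oxopropyl)phosphonate, COP(=O)(OC)C(=[N+]=[N-])C(C)=O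
Why: Ohira–Bestmann (Seyferth–Gilbert) homologation converts the aldehyde into the terminal alkyne under conditions mild enough for the β-silyloxy and chloride groups.

Step 5
Reactants: 5 tert-butyl{[(2S)-1-chloropent-4-yn-2-yl]oxy}dimethylsilane
Product: 8 (3E,6S)-6-[(tert-butyldimethylsilyl)oxy]-7-chloro-4-methylhept-3-en-1-ol, via alkenyldimethylalane 6 (not isolated), via lithium alkenylalanate 7 (not isolated)
Conditions: AlMe3 (2.5 equiv), Cp2ZrCl2 (0.25 equiv), CH2Cl2, 0 °C to rt; evaporate, hexane, n-BuLi, −78 to 0 °C; oxirane, THF, −78 °C to rt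
Reagents that add atoms: trimethylaluminium, C[Al](C)C; oxirane, C1CO1
Why: Zirconium-catalysed Negishi carboalumination adds Me and Al syn across the alkyne with Me on the internal carbon, so C9 and C2 end up trans (1(10)E), and the alanate opens oxirane with retention of that geometry.

Step 6
Reactants: 8 (3E,6S)-6-[(tert-butyldimethylsilyl)oxy]-7-chloro-4-methylhept-3-en-1-ol
Product: 9 tert-butyl{[(2S,4E)-1-chloro-7-iodo-4-methylhept-4-en-2-yl]oxy}dimethylsilane
Conditions: I2, PPh3, imidazole, CH2Cl2, 0 °C to rt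
Reagents that add atoms: iodine, II
Why: Appel-type iodination converts the primary alcohol into the iodide needed for zinc insertion without touching the silyl ether, chloride or alkene.

Step 7
Reactants: 10 but-2-yne-1,4-diol
Product: 11 4-[(4-methoxybenzyl)oxy]but-2-yn-1-ol
Conditions: NaH (1 equiv), 4-methoxybenzyl chloride (0.35 equiv), Bu4NI (cat.), THF/DMF, 0 °C to rt
Reagents that add atoms: 4-methoxybenzyl chloride, COc1ccc(CCl)cc1
Why: Williamson etherification with excess diol gives the mono-ether, which differentiates the future C15 oxygen (PMB) from the future C6 oxygen.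

Step 8
Reactants: 11 4-[(4-methoxybenzyl)oxy]but-2-yn-1-ol
Product: 13 (2Z)-3-iodo-4-[(4-methoxybenzyl)oxy]but-2-en-1-ol, via cyclic alkenylalanate 12 (not isolated)
Conditions: NaAlH2(OCH2CH2OMe)2 (Red-Al, 1.5 equiv), THF, 0 °C to rt; then I2, THF, −78 to 0 °C
Reagents that add atoms: iodine, II
Why: Hydroxyl-directed trans-hydroalumination puts hydride on C5 and aluminium on C4 in a five-membered alanate, and iodinolysis with retention leaves iodine cis to C6, the position C3 must later occupy.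

Step 9
Reactants: 13 (2Z)-3-iodo-4-[(4-methoxybenzyl)oxy]but-2-en-1-ol
Product: 14 tert-butyl({(2Z)-3-iodo-4-[(4-methoxybenzyl)oxy]but-2-en-1-yl}oxy)dimethylsilane
Conditions: TBSCl, imidazole, CH2Cl2, rt
Reagents that add atoms: tert-butyldimethylsilyl chloride, CC(C)(C)[Si](C)(C)Cl
Why: Silylation removes the acidic proton that would quench the organozinc partner and lets both silyl groups be removed together later.

Step 10
Reactants: 9 tert-butyl{[(2S,4E)-1-chloro-7-iodo-4-methylhept-4-en-2-yl]oxy}dimethylsilane, 14 tert-butyl({(2Z)-3-iodo-4-[(4-methoxybenzyl)oxy]but-2-en-1-yl}oxy)dimethylsilane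
Product: 16 (2E,6E,9S)-1,9-bis[(tert-butyldimethylsilyl)oxy]-10-chloro-3-{[(4-methoxybenzyl)oxy]methyl}-7-methyldeca-2,6-diene, via alkylzinc iodide 15 (not isolated)
Conditions: 9, Zn dust (activated with BrCH2CH2Br/Me3SiCl), LiCl, THF, 40 °C; then 14, Pd(dppf)Cl2 (5 mol %), THF/DMF, 50 °C
Reagents that add atoms: none
Why: Negishi alkyl–alkenyl coupling of the homoallylic zinc reagent proceeds with retention at the iodoalkene, so C3 takes the place of iodine cis to C6 and gives the ring-cis C4=C5 geometry; the alkyl chloride is inert to zinc and zerovalent palladium.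

Step 11
Reactants: 16 (2E,6E,9S)-1,9-bis[(tert-butyldimethylsilyl)oxy]-10-chloro-3-{[(4-methoxybenzyl)oxy]methyl}-7-methyldeca-2,6-diene
Product: 18 (2E,6E)-3-{[(4-methoxybenzyl)oxy]methyl}-7-methyl-8-[(2S)-oxiran-2-yl]octa-2,6-dien-1-ol, via chloro diol 17 (not isolated)
Conditions: Bu4NF (3 equiv), THF, 0 °C to rt; then K2CO3, MeOH, rt
Reagents that add atoms: none
Why: Fluoride removes both silyl ethers and the liberated C8 alkoxide displaces the neighbouring primary chloride (intramolecular Williamson, 3-exo-tet) without touching the C8–O bond, so C8 stays S.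

Step 12
Reactants: 18 (2E,6E)-3-{[(4-methoxybenzyl)oxy]methyl}-7-methyl-8-[(2S)-oxiran-2-yl]octa-2,6-dien-1-ol
Product: 19 (2E,6E,9S)-3-{[(4-methoxybenzyl)oxy]methyl}-7-methylundeca-2,6,10-triene-1,9-diol
Conditions: Me3S+ I− (5 equiv), n-BuLi (4.8 equiv), THF, −10 °C; then 18, −10 °C to rt
Reagents that add atoms: trimethylsulfonium iodide, C[S+](C)C.[I-]
Why: Dimethylsulfonium methylide opens the terminal epoxide at C7 and the betaine eliminates Me2S to give the one-carbon-homologated allylic alcohol, again with the C8–O bond intact.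

Step 13
Reactants: 19 (2E,6E,9S)-3-{[(4-methoxybenzyl)oxy]methyl}-7-methylundeca-2,6,10-triene-1,9-diol
Product: 20 (2E,6E,9S)-9-hydroxy-3-{[(4-methoxybenzyl)oxy]methyl}-7-methylundeca-2,6,10-trienal
Conditions: TEMPO (10 mol %), PhI(OAc)2 (1.1 equiv), CH2Cl2, rt
Reagents that add atoms: none
Why: Oxoammonium (TEMPO/PhI(OAc)2) oxidation is selective for the primary allylic alcohol over the secondary one and does not isomerise the trisubstituted enal.

Step 14
Reactants: 20 (2E,6E,9S)-9-hydroxy-3-{[(4-methoxybenzyl)oxy]methyl}-7-methylundeca-2,6,10-trienal, 21 2-(bromomethyl)prop-2-enoic acid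
Product: 22 (3S,5E,9E)-9-{[(4-methoxybenzyl)oxy]methyl}-5-methyl-11-oxoundeca-1,5,9-trien-3-yl 2-(bromomethyl)prop-2-enoate
Conditions: DCC (1.3 equiv), DMAP (5 mol %), CH2Cl2, −10 to 0 °C
Reagents that add atoms: none
Why: Steglich esterification acylates the only free hydroxyl (C8–OH) with retention at C8, and low temperature with little DMAP limits attack on the allylic bromide.

Step 15
Reactants: 22 (3S,5E,9E)-9-{[(4-methoxybenzyl)oxy]methyl}-5-methyl-11-oxoundeca-1,5,9-trien-3-yl 2-(bromomethyl)prop-2-enoate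
Product: 23 (2E,6E)-8-[(2S)-4-(bromomethyl)-5-oxo-2,5-dihydrofuran-2-yl]-3-{[(4-methoxybenzyl)oxy]methyl}-7-methylocta-2,6-dienal
Conditions: second-generation Grubbs catalyst RuCl2(=CHPh)(PCy3)(H2IMes) (10 mol %), CH2Cl2 (5 mM), 40 °C
Reagents that add atoms: none
Why: Ring-closing metathesis between the vinyl group and the 1,1-disubstituted acrylate is the only closure that gives an unstrained (five-membered) ring, the two trisubstituted alkenes being too hindered and wrongly placed to compete.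

Step 16
Reactants: 23 (2E,6E)-8-[(2S)-4-(bromomethyl)-5-oxo-2,5-dihydrofuran-2-yl]-3-{[(4-methoxybenzyl)oxy]methyl}-7-methylocta-2,6-dienal
Product: 25 (6R,7S,8S)-6-hydroxy-15-[(4-methoxybenzyl)oxy]germacra-1(10),4,11(13)-trien-12,8-olide, via allylchromium dichloride 24 (not isolated)
Conditions: CrCl2 (8 equiv), DMF/THF, rt, 23 added by syringe pump over 10 h to 2 mM
Reagents that add atoms: none
Why: Intramolecular Nozaki–Hiyama (chromium Barbier-type) allylation, in which divalent chromium makes an allylchromium whose γ-substituent is locked E-like by the butenolide ring, so a chair Zimmerman–Traxler transition state with the enal residue equatorial gives the 6,7-anti adduct (6R), and C6 bonds to C7 on the face opposite the C8–C9 bond to give the less strained trans-fused lactone (7S).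

Step 17
Reactants: 25 (6R,7S,8S)-6-hydroxy-15-[(4-methoxybenzyl)oxy]germacra-1(10),4,11(13)-trien-12,8-olide
Product: 26 6-O-triethylsilyl ether of 25
Conditions: Et3SiOTf, 2,6-lutidine, CH2Cl2, −78 °C
Reagents that add atoms: triethylsilyl trifluoromethanesulfonate, CC[Si](CC)(CC)OS(=O)(=O)C(F)(F)F
Why: Silylation of the C6 hydroxyl prevents its acylation and any translactonisation to a 6,12-olide during the later base-containing steps.

Step 18
Reactants: 26 6-O-triethylsilyl ether of 25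
Product: 27 (6R,7R,8S)-15-hydroxy-6-[(triethylsilyl)oxy]germacra-1(10),4,11(13)-trien-12,8-olide
Conditions: DDQ (1.3 equiv), CH2Cl2 / pH 7 phosphate buffer (10:1), 0 °C
Reagents that add atoms: none
Why: Oxidative PMB cleavage by DDQ frees only the C15 hydroxyl, and the buffer protects the acid-labile silyl ether.

Step 19
Reactants: 28 (2E)-but-2-enal
Product: 29 (2Z)-2-iodobut-2-enal
Conditions: I2 (1.5 equiv), K2CO3, DMAP (20 mol %), THF/H2O (1:1), rt
Reagents that add atoms: iodine, II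
Why: Amine-catalysed α-iodination of the enal (addition–iodination–elimination) keeps the methyl group trans to the formyl group, so iodine ends up cis to methyl.

Step 20
Reactants: 29 (2Z)-2-iodobut-2-enal
Product: 30 (2Z)-2-iodobut-2-en-1-ol
Conditions: NaBH4, CeCl3·7H2O, MeOH, 0 °C
Reagents that add atoms: none
Why: Luche 1,2-reduction gives the allylic alcohol without touching the C–I bond or the alkene geometry.

Step 21
Reactants: 30 (2Z)-2-iodobut-2-en-1-ol
Product: 32 (2Z)-2-(hydroxymethyl)but-2-enoic acid, via dilithio dianion 31 (not isolated)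
Conditions: n-BuLi (1.05 equiv), Et2O, −78 °C; t-BuLi (2.1 equiv), −78 °C; CO2 (gas), −78 °C to rt; aq. HCl
Reagents that add atoms: carbon dioxide, O=C=O
Why: Iodine–lithium exchange on the lithium alkoxide gives a configurationally stable alkenyllithium (no β-elimination from an alkoxide) that is carboxylated with retention, placing CO2H cis to methyl.

Step 22
Reactants: 32 (2Z)-2-(hydroxymethyl)but-2-enoic acid
Product: 33 (2Z)-2-(acetoxymethyl)but-2-enoic acid
Conditions: Ac2O, pyridine, CH2Cl2, 0 °C to rt; then H2O/THF, acidify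
Reagents that add atoms: acetic anhydride, CC(=O)OC(C)=O
Why: O-acetylation of the primary allylic alcohol under mild conditions, with aqueous cleavage of any mixed carboxylic anhydride, returns the free (Z)-acid.

Step 23
Reactants: 27 (6R,7R,8S)-15-hydroxy-6-[(triethylsilyl)oxy]germacra-1(10),4,11(13)-trien-12,8-olide, 33 (2Z)-2-(acetoxymethyl)but-2-enoic acid
Product: 35 6-O-triethylsilyl ether of the target, via mixed anhydride 34 (not isolated)
Conditions: 33, 2,4,6-trichlorobenzoyl chloride, Et3N, toluene, rt, 2 h; then 27, toluene, 70 °C (no DMAP)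
Reagents that add atoms: none
Why: Mixed-anhydride (Yamaguchi-type) esterification run without a nucleophilic amine catalyst transfers the hindered (Z)-acyl group to the primary allylic C15–OH without Z-to-E isomerisation.

Step 24
Reactants: 35 6-O-triethylsilyl ether of the target
Product: 36 (6R,7S,8S)-15-{[(2Z)-2-(acetoxymethyl)but-2-enoyl]oxy}-6-hydroxygermacra-1(10),4,11(13)-trien-12,8-olide (CNP0184624.2)
Conditions: HF·pyridine, pyridine, THF, 0 °C to rt
Reagents that add atoms: none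
Why: Fluoride-mediated desilylation under buffered acidic conditions frees the C6 hydroxyl without cleaving the two esters, the allylic acetate or the α-methylene lactone.

**Compound list**
1 | ethyl 4-chloro-3-oxobutanoate | CCOC(=O)CC(=O)CCl | starting material
2 | ethyl (3S)-4-chloro-3-hydroxybutanoate | CCOC(=O)C[C@H](O)CCl | intermediate
3 | ethyl (3S)-3-[(tert-butyldimethylsilyl)oxy]-4-chlorobutanoate | CCOC(=O)C[C@H](O[Si](C)(C)C(C)(C)C)CCl | intermediate
4 | (3S)-3-[(tert-butyldimethylsilyl)oxy]-4-chlorobutanal | O=CC[C@H](O[Si](C)(C)C(C)(C)C)CCl | intermediate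
5 | tert-butyl{[(2S)-1-chloropent-4-yn-2-yl]oxy}dimethylsilane | C#CC[C@H](O[Si](C)(C)C(C)(C)C)CCl | intermediate
6 | [(1E,4S)-4-[(tert-butyldimethylsilyl)oxy]-5-chloro-2-methylpent-1-en-1-yl]dimethylalane (not isolated) | C[Al](C)/C=C(\C)C[C@H](O[Si](C)(C)C(C)(C)C)CCl | intermediate
7 | lithium butyl[(1E,4S)-4-[(tert-butyldimethylsilyl)oxy]-5-chloro-2-methylpent-1-en-1-yl]dimethylalanate (not isolated) | [Li+].CCCC[Al-](C)(C)/C=C(\C)C[C@H](O[Si](C)(C)C(C)(C)C)CCl | intermediate
8 | (3E,6S)-6-[(tert-butyldimethylsilyl)oxy]-7-chloro-4-methylhept-3-en-1-ol | OCC/C=C(\C)C[C@H](O[Si](C)(C)C(C)(C)C)CCl | intermediate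
9 | tert-butyl{[(2S,4E)-1-chloro-7-iodo-4-methylhept-4-en-2-yl]oxy}dimethylsilane | ICC/C=C(\C)C[C@H](O[Si](C)(C)C(C)(C)C)CCl | intermediate
10 | but-2-yne-1,4-diol | OCC#CCO | starting material
11 | 4-[(4-methoxybenzyl)oxy]but-2-yn-1-ol | OCC#CCOCc1ccc(OC)cc1 | intermediate
12 | sodium cyclic alkenylalanate (2,5-dihydro-1,2-oxaluminol-2-uide bearing two 2-methoxyethoxy groups and the CH2OPMB arm on C3; not isolated) | [Na+].COCCO[Al-]1(OCCOC)OCC=C1COCc2ccc(OC)cc2 | intermediate
13 | (2Z)-3-iodo-4-[(4-methoxybenzyl)oxy]but-2-en-1-ol (I cis to CH2OH) | OC/C=C(\I)COCc1ccc(OC)cc1 | intermediate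
14 | tert-butyl({(2Z)-3-iodo-4-[(4-methoxybenzyl)oxy]but-2-en-1-yl}oxy)dimethylsilane | CC(C)(C)[Si](C)(C)OC/C=C(\I)COCc1ccc(OC)cc1 | intermediate
15 | [(3E,6S)-6-[(tert-butyldimethylsilyl)oxy]-7-chloro-4-methylhept-3-en-1-yl]zinc iodide (not isolated) | I[Zn]CC/C=C(\C)C[C@H](O[Si](C)(C)C(C)(C)C)CCl | intermediate
16 | (2E,6E,9S)-1,9-bis[(tert-butyldimethylsilyl)oxy]-10-chloro-3-{[(4-methoxybenzyl)oxy]methyl}-7-methyldeca-2,6-diene (C3 chain cis to CH2OTBS) | CC(C)(C)[Si](C)(C)OC/C=C(\CC/C=C(\C)C[C@H](O[Si](C)(C)C(C)(C)C)CCl)COCc1ccc(OC)cc1 | intermediate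
17 | (2E,6E,9S)-10-chloro-3-{[(4-methoxybenzyl)oxy]methyl}-7-methyldeca-2,6-diene-1,9-diol (not isolated) | OC/C=C(\CC/C=C(\C)C[C@H](O)CCl)COCc1ccc(OC)cc1 | intermediate
18 | (2E,6E)-3-{[(4-methoxybenzyl)oxy]methyl}-7-methyl-8-[(2S)-oxiran-2-yl]octa-2,6-dien-1-ol | OC/C=C(\CC/C=C(\C)C[C@H]1CO1)COCc2ccc(OC)cc2 | intermediate
19 | (2E,6E,9S)-3-{[(4-methoxybenzyl)oxy]methyl}-7-methylundeca-2,6,10-triene-1,9-diol | OC/C=C(\CC/C=C(\C)C[C@H](O)C=C)COCc1ccc(OC)cc1 | intermediate
20 | (2E,6E,9S)-9-hydroxy-3-{[(4-methoxybenzyl)oxy]methyl}-7-methylundeca-2,6,10-trienal | O=C/C=C(\CC/C=C(\C)C[C@H](O)C=C)COCc1ccc(OC)cc1 | intermediate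
21 | 2-(bromomethyl)prop-2-enoic acid | C=C(CBr)C(=O)O | starting material
22 | (3S,5E,9E)-9-{[(4-methoxybenzyl)oxy]methyl}-5-methyl-11-oxoundeca-1,5,9-trien-3-yl 2-(bromomethyl)prop-2-enoate | O=C/C=C(\CC/C=C(\C)C[C@H](OC(=O)C(=C)CBr)C=C)COCc1ccc(OC)cc1 | intermediate
23 | (2E,6E)-8-[(2S)-4-(bromomethyl)-5-oxo-2,5-dihydrofuran-2-yl]-3-{[(4-methoxybenzyl)oxy]methyl}-7-methylocta-2,6-dienal | O=C/C=C(\CC/C=C(\C)C[C@@H]1OC(=O)C(CBr)=C1)COCc2ccc(OC)cc2 | intermediate
24 | allylchromium dichloride derived from 23 (CH2Br replaced by CH2CrCl2; not isolated) | O=C/C=C(\CC/C=C(\C)C[C@@H]1OC(=O)C(C[Cr](Cl)Cl)=C1)COCc2ccc(OC)cc2 | intermediate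
25 | (6R,7S,8S)-6-hydroxy-15-[(4-methoxybenzyl)oxy]germacra-1(10),4,11(13)-trien-12,8-olide (1(10)E; C3 cis to C6; trans-fused lactone; 6α-OH) | C=C1C(=O)O[C@H]2C/C(C)=C/CC/C(COCc3ccc(OC)cc3)=C\[C@@H](O)[C@H]12 | intermediate
26 | 6-O-triethylsilyl ether of 25 (same configuration; formal descriptors 6R,7R,8S) | C=C1C(=O)O[C@H]2C/C(C)=C/CC/C(COCc3ccc(OC)cc3)=C\[C@@H](O[Si](CC)(CC)CC)[C@H]12 | intermediate
27 | (6R,7R,8S)-15-hydroxy-6-[(triethylsilyl)oxy]germacra-1(10),4,11(13)-trien-12,8-olide | C=C1C(=O)O[C@H]2C/C(C)=C/CC/C(CO)=C\[C@@H](O[Si](CC)(CC)CC)[C@H]12 | intermediate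
28 | (2E)-but-2-enal | C/C=C/C=O | starting material
29 | (2Z)-2-iodobut-2-enal (I cis to CH3) | C/C=C(\I)C=O | intermediate
30 | (2Z)-2-iodobut-2-en-1-ol | C/C=C(\I)CO | intermediate
31 | dilithio dianion of 30 (C2–Li and O–Li; not isolated) | C/C=C(\[Li])CO[Li] | intermediate
32 | (2Z)-2-(hydroxymethyl)but-2-enoic acid (CO2H cis to CH3) | C/C=C(\C(=O)O)CO | intermediate
33 | (2Z)-2-(acetoxymethyl)but-2-enoic acid | C/C=C(\C(=O)O)COC(C)=O | intermediate
34 | (2Z)-2-(acetoxymethyl)but-2-enoic 2,4,6-trichlorobenzoic anhydride (not isolated) | C/C=C(\C(=O)OC(=O)c1c(Cl)cc(Cl)cc1Cl)COC(C)=O | intermediate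
35 | 6-O-triethylsilyl ether of the target (same configuration; formal descriptors 6R,7R,8S) | C=C1C(=O)O[C@H]2C/C(C)=C/CC/C(COC(=O)/C(=C\C)COC(C)=O)=C\[C@@H](O[Si](CC)(CC)CC)[C@H]12 | intermediate
36 | (6R,7S,8S)-15-{[(2Z)-2-(acetoxymethyl)but-2-enoyl]oxy}-6-hydroxygermacra-1(10),4,11(13)-trien-12,8-olide (CNP0184624.2) | C=C1C(=O)O[C@H]2C/C(C)=C/CC/C(COC(=O)/C(=C\C)COC(C)=O)=C\[C@@H](O)[C@H]12 | target

**Step count and risk**

Total: 24 steps. Longest linear sequence: 17 steps (steps 1–6, 10–18, 23, 24, from compound 1).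

Most likely to fail:

Step 16 (chromium-mediated ring closure). The ten-membered ring may form in modest yield, and the ring may override the chair preference at C6. The configuration of 25 must be confirmed by NOE and J(H6,H7), J(H7,H8) data.

Step 15 (metathesis of the bromomethyl acrylate). The allylic bromide and the polyene may erode catalyst turnover. Fallback, setting out from 20 and returning at 23: the bromide is introduced after the ring is made. DCC/DMAP esterification of 20 with 2-{[(tert-butyldimethylsilyl)oxy]methyl}prop-2-enoic acid gives (3S,5E,9E)-9-{[(4-methoxybenzyl)oxy]methyl}-5-methyl-11-oxoundeca-1,5,9-trien-3-yl 2-{[(tert-butyldimethylsilyl)oxy]methyl}prop-2-enoate F4. Ring-closing metathesis with the same ruthenium catalyst gives the silyloxymethyl butenolide (2E,6E)-8-[(2S)-4-{[(tert-butyldimethylsilyl)oxy]methyl}-5-oxo-2,5-dihydrofuran-2-yl]-3-{[(4-methoxybenzyl)oxy]methyl}-7-methylocta-2,6-dienal F5. HF·pyridine in THF gives the hydroxymethyl butenolide (2E,6E)-8-[(2S)-4-(hydroxymethyl)-5-oxo-2,5-dihydrofuran-2-yl]-3-{[(4-methoxybenzyl)oxy]methyl}-7-methylocta-2,6-dienal F6. MsCl/Et3N in CH2Cl2 at −20 °C gives the corresponding allylic mesylate F7, and LiBr in THF displaces it to give 23.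

Step 5 (carboalumination with oxirane trapping). Opening of oxirane by the alanate can be sluggish on a functionalised substrate. Fallback, setting out from 5 and returning at 16: the same carboalumination is quenched with I2 to give tert-butyl{[(2S,4E)-1-chloro-5-iodo-4-methylpent-4-en-2-yl]oxy}dimethylsilane F1. Stille coupling with tributyl(vinyl)stannane (Pd(PPh3)4, DMF, 60 °C) gives tert-butyl{[(2S,4E)-1-chloro-4-methylhepta-4,6-dien-2-yl]oxy}dimethylsilane F2. 9-BBN in THF hydroborates only the terminal vinyl group to give 9-[(3E,6S)-6-[(tert-butyldimethylsilyl)oxy]-7-chloro-4-methylhept-3-en-1-yl]-9-borabicyclo[3.3.1]nonane F3. This is used at once in a B-alkyl Suzuki–Miyaura coupling with 14 (Pd(dppf)Cl2, AsPh3, Cs2CO3, DMF/THF/H2O) to give 16, bypassing 8, 9 and 15.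

**Further compounds**
F1 | step 5 | tert-butyl{[(2S,4E)-1-chloro-5-iodo-4-methylpent-4-en-2-yl]oxy}dimethylsilane | I/C=C(\C)C[C@H](O[Si](C)(C)C(C)(C)C)CCl
F2 | step 5 | tert-butyl{[(2S,4E)-1-chloro-4-methylhepta-4,6-dien-2-yl]oxy}dimethylsilane | C=C/C=C(\C)C[C@H](O[Si](C)(C)C(C)(C)C)CCl
F3 | step 5 | 9-[(3E,6S)-6-[(tert-butyldimethylsilyl)oxy]-7-chloro-4-methylhept-3-en-1-yl]-9-borabicyclo[3.3.1]nonane | C1CCC2CCCC1B2CC/C=C(\C)C[C@H](O[Si](C)(C)C(C)(C)C)CCl
F4 | step 15 | (3S,5E,9E)-9-{[(4-methoxybenzyl)oxy]methyl}-5-methyl-11-oxoundeca-1,5,9-trien-3-yl 2-{[(tert-butyldimethylsilyl)oxy]methyl}prop-2-enoate | O=C/C=C(\CC/C=C(\C)C[C@H](OC(=O)C(=C)CO[Si](C)(C)C(C)(C)C)C=C)COCc1ccc(OC)cc1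
F5 | step 15 | (2E,6E)-8-[(2S)-4-{[(tert-butyldimethylsilyl)oxy]methyl}-5-oxo-2,5-dihydrofuran-2-yl]-3-{[(4-methoxybenzyl)oxy]methyl}-7-methylocta-2,6-dienal | O=C/C=C(\CC/C=C(\C)C[C@@H]1OC(=O)C(CO[Si](C)(C)C(C)(C)C)=C1)COCc2ccc(OC)cc2
F6 | step 15 | (2E,6E)-8-[(2S)-4-(hydroxymethyl)-5-oxo-2,5-dihydrofuran-2-yl]-3-{[(4-methoxybenzyl)oxy]methyl}-7-methylocta-2,6-dienal | O=C/C=C(\CC/C=C(\C)C[C@@H]1OC(=O)C(CO)=C1)COCc2ccc(OC)cc2
F7 | step 15 | {(5S)-5-[(2E,6E)-7-{[(4-methoxybenzyl)oxy]methyl}-3-methyl-9-oxonona-2,6-dien-1-yl]-2-oxo-2,5-dihydrofuran-3-yl}methyl methanesulfonate | O=C/C=C(\CC/C=C(\C)C[C@@H]1OC(=O)C(COS(C)(=O)=O)=C1)COCc2ccc(OC)cc2
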